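**Retrosynthetic overview**

1. The two esters are made last: the C4 propanoate by Mitsunobu inversion of a 4,5-trans allylic alcohol, the C6 (E)-4-hydroxy-2-methylbut-2-enoate by Steglich acylation of an α-ketol. Two primary TBS ethers are removed at the end.
2. The only ring, the cyclohexenone, is closed in one event by forming the C5–C6 bond: an intramolecular carbonyl-ene reaction of an acyclic (Z)-enone keto aldehyde. This also sets the C5 and C6 stereocentres, frees the C6 hydroxyl alone and leaves an isopropenyl group that is hydrogenated to isopropyl.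
3. Enabling feature: the vicinal dicarbonyl C1(=O)–C6H=O (a chelating, glyoxylate-like enophile) is held by the (Z)-C2=C3 double bond next to the C5=C(CH3)2 alkene, whose allylic methyl hydrogens make it the ene donor. The precursor contains no ring.
4. The acyclic precursor comes from 3-methylbut-2-enal, a silyl propargyl ether and a glycolic Weinreb amide, by catalytic asymmetric alkynylation (C4), hydroxyl-directed trans-hydroalumination/iodination ((Z)-alkene), vinyllithium acylation and oxidation.
5. Stereochemical relay: C4 (catalyst) controls C5 and C6 (ene, all-trans), and C4 is then inverted when the propanoate is introduced.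

Key step: step 6

Remark: C1–C6 mean the ring atoms numbered as in cyclohex-2-en-1-one (C1 ketone, C2 bearing CH2O, C4 bearing the propanoate oxygen, C5 isopropyl, C6 bearing the butenoate oxygen) or the acyclic atoms that become them; TBS = tert-butyldimethylsilyl, PMB = 4-methoxybenzyl.
Remark: 2-hydroxy-N-methoxy-N-methylacetamide is taken as a catalogue compound, and the ProPhenol antipode is chosen so that the (S)-carbinol is formed.

**Route**

Step 1
Reactants: 1 3-methylbut-2-enal; 2 tert-butyldimethyl(prop-2-yn-1-yloxy)silane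
Product: 4 (4S)-1-[(tert-butyldimethylsilyl)oxy]-6-methylhept-5-en-2-yn-4-ol, via alkynyl(methyl)zinc 3 (not isolated)
Conditions: 2, Me2Zn (3 equiv), ProPhenol ligand (10 mol %, antipode giving the (S)-carbinol), Ph3PO (20 mol %), toluene, 0 °C; then 1, 0 → 4 °C
Reagents that add atoms: none
Why: The alkynylzinc made with Me2Zn adds to the enal carbonyl inside the chiral dinuclear catalyst assembled from Me2Zn and the ProPhenol ligand (catalytic asymmetric alkynylation of an α,β-unsaturated aldehyde), so the C4 stereocentre is set by enantioface selection of the catalyst.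

Step 2
Reactants: 4 (4S)-1-[(tert-butyldimethylsilyl)oxy]-6-methylhept-5-en-2-yn-4-ol
Product: 6 (2Z,4S)-1-[(tert-butyldimethylsilyl)oxy]-2-iodo-6-methylhepta-2,5-dien-4-ol, via vinylalanate 5 (not isolated)
Conditions: NaAlH2(OCH2CH2OMe)2, THF, 0 °C; then I2, THF, −78 °C
Reagents that add atoms: iodine, II
Why: The alkoxyaluminium hydride formed at the C4 oxygen delivers hydride to the near alkyne carbon (hydroxyl-directed trans-hydroalumination), which places aluminium on C2 cis to C4, and iododealumination with retention then fixes the (Z)-iodoalkene without touching C4.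

Step 3
Reactants: 6 (2Z,4S)-1-[(tert-butyldimethylsilyl)oxy]-2-iodo-6-methylhepta-2,5-dien-4-ol
Product: 7 tert-butyl({(2Z,4S)-2-iodo-4-[(4-methoxybenzyl)oxy]-6-methylhepta-2,5-dien-1-yl}oxy)dimethylsilane
Conditions: NaH, 4-methoxybenzyl chloride, Bu4NI (cat.), THF/DMF, 0 °C → rt
Reagents that add atoms: 4-methoxybenzyl chloride, COc1ccc(CCl)cc1
Why: Williamson etherification of the C4 alkoxide gives a PMB ether that cannot migrate to the neighbouring vinyl anion of step 4 and is later removed oxidatively beside silyl ethers and esters, with C4 untouched.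

Step 4
Reactants: 7 tert-butyl({(2Z,4S)-2-iodo-4-[(4-methoxybenzyl)oxy]-6-methylhepta-2,5-dien-1-yl}oxy)dimethylsilane; 8 2-hydroxy-N-methoxy-N-methylacetamide
Product: 11 (3Z,5S)-3-{[(tert-butyldimethylsilyl)oxy]methyl}-1-hydroxy-5-[(4-methoxybenzyl)oxy]-7-methylocta-3,6-dien-2-one, via vinyllithium 9 (not isolated), via magnesium alkoxide 10 (not isolated)
Conditions: 8, i-PrMgCl (1.0 equiv), THF, −20 °C; separately 7, t-BuLi (2.1 equiv), Et2O, −78 °C; then combined, −78 → 0 °C; aq. NH4Cl
Reagents that add atoms: none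
Why: Iodine–lithium exchange keeps the alkene geometry and the vinyllithium acylates the Weinreb amide, whose chelated tetrahedral intermediate survives until work-up (Weinreb ketone synthesis), so the (Z)-enone ketol forms without over-addition and without a new stereocentre.

Step 5
Reactants: 11 (3Z,5S)-3-{[(tert-butyldimethylsilyl)oxy]methyl}-1-hydroxy-5-[(4-methoxybenzyl)oxy]-7-methylocta-3,6-dien-2-one
Product: 12 (3Z,5S)-3-{[(tert-butyldimethylsilyl)oxy]methyl}-5-[(4-methoxybenzyl)oxy]-7-methyl-2-oxoocta-3,6-dienal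
Conditions: Dess–Martin periodinane, pyridine, CH2Cl2, 0 °C; filtered, concentrated cold and used at once
Reagents that add atoms: none
Why: Dess–Martin oxidation of the primary α-ketol gives the vicinal keto aldehyde under buffered, water-free conditions that leave the silyl and PMB ethers, both alkenes and C4 unchanged.

Step 6
Reactants: 12 (3Z,5S)-3-{[(tert-butyldimethylsilyl)oxy]methyl}-5-[(4-methoxybenzyl)oxy]-7-methyl-2-oxoocta-3,6-dienal
Product: 13 (4R,5R,6R)-2-{[(tert-butyldimethylsilyl)oxy]methyl}-6-hydroxy-4-[(4-methoxybenzyl)oxy]-5-(prop-1-en-2-yl)cyclohex-2-en-1-one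
Conditions: Sc(OTf)3 (10 mol %), 4 Å MS, CH2Cl2, −40 → −20 °C
Reagents that add atoms: none
Why: Chelation of the C1/C6 dicarbonyl by Sc(OTf)3 makes the aldehyde carbon C6 a strong enophile that is attacked by C5 of the trisubstituted alkene while an allylic methyl hydrogen passes to the aldehyde oxygen through a six-membered array, a concerted but asynchronous intramolecular carbonyl-ene reaction of type 1 whose closest precedents are the Lewis-acid cyclisation of citronellal to isopulegol and Lewis-acid-catalysed glyoxylate-ene reactions. The cyclohexenone ring closes 6-exo-trig at the aldehyde, C5 becoming a ring atom and the former alkene carbon staying outside the ring as the isopropenyl group. The C6 stereocentre is controlled by the chelate, which holds the aldehyde oxygen s-cis to the ketone oxygen and therefore pseudo-equatorial, the arrangement from which it also reaches the allylic hydrogen, so that hydroxyl and isopropenyl should end up trans. The C5 stereocentre is controlled by the existing C4 centre, because in the chair-like transition state C4–H eclipses the C5=C bond to avoid allylic 1,3-strain with the cis methyl group, which puts the PMB ether pseudo-equatorial and anti to the new bond, so the all-trans (4R,5R,6R) isomer should predominate. The step needs chemoselectivity for the ene path over stepwise Prins closure and ionisation of the allylic ether, secured by a mild catalytic oxophilic Lewis acid at low temperature, and regioselectivity for bonding at C5, secured by the six-membered ring size and charge build-up at the tertiary alkene carbon, while the (Z) geometry of C2=C3 lets the two termini meet at all.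

Step 7
Reactants: 13 (4R,5R,6R)-2-{[(tert-butyldimethylsilyl)oxy]methyl}-6-hydroxy-4-[(4-methoxybenzyl)oxy]-5-(prop-1-en-2-yl)cyclohex-2-en-1-one
Product: 14 (4R,5R,6R)-2-{[(tert-butyldimethylsilyl)oxy]methyl}-6-hydroxy-4-[(4-methoxybenzyl)oxy]-5-(propan-2-yl)cyclohex-2-en-1-one
Conditions: H2 (1 atm), RhCl(PPh3)3 (5 mol %), benzene, rt
Reagents that add atoms: none
Why: Homogeneous hydrogenation with RhCl(PPh3)3 saturates only the unhindered 1,1-disubstituted isopropenyl alkene (as in carvone to carvotanacetone) and leaves the conjugated trisubstituted enone and the PMB ether, and no stereocentre is formed because the new CH carries two methyl groups.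

Step 8
Reactants: 15 2-[(tert-butyldimethylsilyl)oxy]acetaldehyde; 16 ethyl 2-(triphenyl-λ5-phosphanylidene)propanoate
Product: 17 ethyl (2E)-4-[(tert-butyldimethylsilyl)oxy]-2-methylbut-2-enoate
Conditions: CH2Cl2, rt
Reagents that add atoms: none
Why: Wittig olefination with a stabilised ylide should give the (E)-trisubstituted enoate, ester trans to the CH2O group, and creates no stereocentre.

Step 9
Reactants: 17 ethyl (2E)-4-[(tert-butyldimethylsilyl)oxy]-2-methylbut-2-enoate
Product: 18 (2E)-4-[(tert-butyldimethylsilyl)oxy]-2-methylbut-2-enoic acid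
Conditions: LiOH, THF/H2O, rt; then 1 M HCl to pH 4, 0 °C
Reagents that add atoms: lithium hydroxide, [Li+].[OH-]
Why: Saponification of the ethyl ester by hydroxide is tolerated by the primary TBS ether, and brief cold acidification frees the acid without changing the alkene geometry.

Step 10
Reactants: 14 (4R,5R,6R)-2-{[(tert-butyldimethylsilyl)oxy]methyl}-6-hydroxy-4-[(4-methoxybenzyl)oxy]-5-(propan-2-yl)cyclohex-2-en-1-one; 18 (2E)-4-[(tert-butyldimethylsilyl)oxy]-2-methylbut-2-enoic acid
Product: 19 (4R,5S,6R)-2-{[(tert-butyldimethylsilyl)oxy]methyl}-6-({(2E)-4-[(tert-butyldimethylsilyl)oxy]-2-methylbut-2-enoyl}oxy)-4-[(4-methoxybenzyl)oxy]-5-(propan-2-yl)cyclohex-2-en-1-one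
Conditions: DCC, DMAP (cat.), CH2Cl2, 0 °C → rt
Reagents that add atoms: none
Why: Steglich esterification acylates the only free hydroxyl (C6) without breaking its C–O bond, so C6 keeps its configuration, and the equatorial α-acyloxy ketone is also the thermodynamically preferred epimer.

Step 11
Reactants: 19 (4R,5S,6R)-2-{[(tert-butyldimethylsilyl)oxy]methyl}-6-({(2E)-4-[(tert-butyldimethylsilyl)oxy]-2-methylbut-2-enoyl}oxy)-4-[(4-methoxybenzyl)oxy]-5-(propan-2-yl)cyclohex-2-en-1-one
Product: 20 (4R,5S,6R)-2-{[(tert-butyldimethylsilyl)oxy]methyl}-6-({(2E)-4-[(tert-butyldimethylsilyl)oxy]-2-methylbut-2-enoyl}oxy)-4-hydroxy-5-(propan-2-yl)cyclohex-2-en-1-one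
Conditions: DDQ, CH2Cl2/pH 7 buffer, 0 °C
Reagents that add atoms: none
Why: Oxidative PMB cleavage by DDQ (hydride abstraction, hydrolysis of the oxocarbenium ion) frees the C4 hydroxyl with retention and spares the silyl ethers, both esters and the enone.

Step 12
Reactants: 20 (4R,5S,6R)-2-{[(tert-butyldimethylsilyl)oxy]methyl}-6-({(2E)-4-[(tert-butyldimethylsilyl)oxy]-2-methylbut-2-enoyl}oxy)-4-hydroxy-5-(propan-2-yl)cyclohex-2-en-1-one; 21 propanoic acid
Product: 22 (4S,5S,6R)-2-{[(tert-butyldimethylsilyl)oxy]methyl}-6-({(2E)-4-[(tert-butyldimethylsilyl)oxy]-2-methylbut-2-enoyl}oxy)-4-(propanoyloxy)-5-(propan-2-yl)cyclohex-2-en-1-one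
Conditions: PPh3, DIAD, toluene, 0 °C → rt
Reagents that add atoms: none
Why: In the Mitsunobu reaction the C4 hydroxyl is activated as an alkoxyphosphonium ion and displaced by propanoate in an SN2 step with inversion, which turns the 4,5-trans alcohol into the 4,5-cis (4S) propanoate, the allylic position helping the displacement as in inversions of trans-2-isopropylcyclohexanols.

Step 13
Reactants: 22 (4S,5S,6R)-2-{[(tert-butyldimethylsilyl)oxy]methyl}-6-({(2E)-4-[(tert-butyldimethylsilyl)oxy]-2-methylbut-2-enoyl}oxy)-4-(propanoyloxy)-5-(propan-2-yl)cyclohex-2-en-1-one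
Product: 23 (4S,5S,6R)-2-(hydroxymethyl)-6-{[(2E)-4-hydroxy-2-methylbut-2-enoyl]oxy}-4-(propanoyloxy)-5-(propan-2-yl)cyclohex-2-en-1-one
Conditions: HF·pyridine, THF/pyridine, 0 °C → rt
Reagents that add atoms: none
Why: Fluoride cleaves both primary TBS ethers under weakly acidic conditions that should avoid acyl migration and base-induced elimination of the γ-acyloxy enone, and no stereocentre is affected.

**Compound list**

1 | 3-methylbut-2-enal | CC(C)=CC=O | starting material
2 | tert-butyldimethyl(prop-2-yn-1-yloxy)silane | C#CCO[Si](C)(C)C(C)(C)C | starting material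
3 | {3-[(tert-butyldimethylsilyl)oxy]prop-1-yn-1-yl}(methyl)zinc | C[Zn]C#CCO[Si](C)(C)C(C)(C)C | intermediate
4 | (4S)-1-[(tert-butyldimethylsilyl)oxy]-6-methylhept-5-en-2-yn-4-ol | CC(C)=C[C@H](O)C#CCO[Si](C)(C)C(C)(C)C | intermediate
5 | sodium cyclic alkoxy(vinyl)alanate of 4 (five-membered ring O–Al–C2=C3–C4; two 2-methoxyethoxy groups on aluminium) | [Na+].CC(C)=C[C@@H]1O[Al-](OCCOC)(OCCOC)C(CO[Si](C)(C)C(C)(C)C)=C1 | intermediate
6 | (2Z,4S)-1-[(tert-butyldimethylsilyl)oxy]-2-iodo-6-methylhepta-2,5-dien-4-ol | CC(C)=C[C@H](O)/C=C(\I)CO[Si](C)(C)C(C)(C)C | intermediate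
7 | tert-butyl({(2Z,4S)-2-iodo-4-[(4-methoxybenzyl)oxy]-6-methylhepta-2,5-dien-1-yl}oxy)dimethylsilane | CC(C)=C[C@H](OCc1ccc(OC)cc1)/C=C(\I)CO[Si](C)(C)C(C)(C)C | intermediate
8 | 2-hydroxy-N-methoxy-N-methylacetamide | CON(C)C(=O)CO | starting material
9 | vinyllithium from 7 (lithium in place of iodine; alkene geometry retained) | CC(C)=C[C@H](OCc1ccc(OC)cc1)/C=C(\[Li])CO[Si](C)(C)C(C)(C)C | intermediate
10 | chloromagnesium 2-[methoxy(methyl)amino]-2-oxoethan-1-olate | CON(C)C(=O)CO[Mg]Cl | intermediate
11 | (3Z,5S)-3-{[(tert-butyldimethylsilyl)oxy]methyl}-1-hydroxy-5-[(4-methoxybenzyl)oxy]-7-methylocta-3,6-dien-2-one | CC(C)=C[C@H](OCc1ccc(OC)cc1)/C=C(\C(=O)CO)CO[Si](C)(C)C(C)(C)C | intermediate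
12 | (3Z,5S)-3-{[(tert-butyldimethylsilyl)oxy]methyl}-5-[(4-methoxybenzyl)oxy]-7-methyl-2-oxoocta-3,6-dienal | CC(C)=C[C@H](OCc1ccc(OC)cc1)/C=C(\C(=O)C=O)CO[Si](C)(C)C(C)(C)C | intermediate
13 | (4R,5R,6R)-2-{[(tert-butyldimethylsilyl)oxy]methyl}-6-hydroxy-4-[(4-methoxybenzyl)oxy]-5-(prop-1-en-2-yl)cyclohex-2-en-1-one | COc1ccc(CO[C@@H]2C=C(CO[Si](C)(C)C(C)(C)C)C(=O)[C@H](O)[C@H]2C(C)=C)cc1 | intermediate
14 | (4R,5R,6R)-2-{[(tert-butyldimethylsilyl)oxy]methyl}-6-hydroxy-4-[(4-methoxybenzyl)oxy]-5-(propan-2-yl)cyclohex-2-en-1-one | COc1ccc(CO[C@@H]2C=C(CO[Si](C)(C)C(C)(C)C)C(=O)[C@H](O)[C@H]2C(C)C)cc1 | intermediate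
15 | 2-[(tert-butyldimethylsilyl)oxy]acetaldehyde | O=CCO[Si](C)(C)C(C)(C)C | starting material
16 | ethyl 2-(triphenyl-λ5-phosphanylidene)propanoate | CCOC(=O)C(C)=P(c1ccccc1)(c1ccccc1)c1ccccc1 | starting material
17 | ethyl (2E)-4-[(tert-butyldimethylsilyl)oxy]-2-methylbut-2-enoate | CCOC(=O)/C(C)=C/CO[Si](C)(C)C(C)(C)C | intermediate
18 | (2E)-4-[(tert-butyldimethylsilyl)oxy]-2-methylbut-2-enoic acid | OC(=O)/C(C)=C/CO[Si](C)(C)C(C)(C)C | intermediate
19 | (4R,5S,6R)-2-{[(tert-butyldimethylsilyl)oxy]methyl}-6-({(2E)-4-[(tert-butyldimethylsilyl)oxy]-2-methylbut-2-enoyl}oxy)-4-[(4-methoxybenzyl)oxy]-5-(propan-2-yl)cyclohex-2-en-1-one | COc1ccc(CO[C@@H]2C=C(CO[Si](C)(C)C(C)(C)C)C(=O)[C@H](OC(=O)/C(C)=C/CO[Si](C)(C)C(C)(C)C)[C@H]2C(C)C)cc1 | intermediate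
20 | (4R,5S,6R)-2-{[(tert-butyldimethylsilyl)oxy]methyl}-6-({(2E)-4-[(tert-butyldimethylsilyl)oxy]-2-methylbut-2-enoyl}oxy)-4-hydroxy-5-(propan-2-yl)cyclohex-2-en-1-one | O[C@@H]1C=C(CO[Si](C)(C)C(C)(C)C)C(=O)[C@H](OC(=O)/C(C)=C/CO[Si](C)(C)C(C)(C)C)[C@H]1C(C)C | intermediate
21 | propanoic acid | CCC(=O)O | starting material
22 | (4S,5S,6R)-2-{[(tert-butyldimethylsilyl)oxy]methyl}-6-({(2E)-4-[(tert-butyldimethylsilyl)oxy]-2-methylbut-2-enoyl}oxy)-4-(propanoyloxy)-5-(propan-2-yl)cyclohex-2-en-1-one | CCC(=O)O[C@H]1C=C(CO[Si](C)(C)C(C)(C)C)C(=O)[C@H](OC(=O)/C(C)=C/CO[Si](C)(C)C(C)(C)C)[C@H]1C(C)C | intermediate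
23 | (4S,5S,6R)-2-(hydroxymethyl)-6-{[(2E)-4-hydroxy-2-methylbut-2-enoyl]oxy}-4-(propanoyloxy)-5-(propan-2-yl)cyclohex-2-en-1-one | CCC(=O)O[C@H]1C=C(CO)C(=O)[C@H](OC(=O)/C(C)=C/CO)[C@H]1C(C)C | target

**Step count and risks**

Total step count: 13. Longest linear sequence: 11 steps (steps 1–7 and 10–13); steps 8 and 9 make the side-chain acid.

Steps most likely to fail:

Step 6 (key step). The concerted ene path may leak into stepwise cationic closure with unselective proton loss, the doubly allylic C4 ether may ionise, the chelating ketol product may inhibit the catalyst, and facial control at C5 may erode if the alkoxy group takes the inside position. The fallback runs the closure deliberately as a cationic cyclisation with halide capture. Setting out from 12, TiCl4 (1.1 equiv) in CH2Cl2 at −78 °C should give the chloro-Prins product (4R,5R,6R)-2-{[(tert-butyldimethylsilyl)oxy]methyl}-5-(2-chloropropan-2-yl)-6-hydroxy-4-[(4-methoxybenzyl)oxy]cyclohex-2-en-1-one F1 through the same chelated chair. Radical dechlorination with Bu3SnH and AIBN in benzene at 80 °C would then give the isopropyl compound directly, so the fallback comes back to the route at 14 and step 7 is not needed.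

Step 12. The activated C4 oxygen may be lost by elimination toward a cross-conjugated dienone that aromatises, or displacement next to the isopropyl group may be so slow with a weakly acidic partner that acyl transfer with retention competes. The fallback separates activation from displacement. Setting out from 20, ClCH2SO2Cl and pyridine in CH2Cl2 at 0 °C should give, with retention, the sulfonate (4R,5R,6R)-2-{[(tert-butyldimethylsilyl)oxy]methyl}-6-({(2E)-4-[(tert-butyldimethylsilyl)oxy]-2-methylbut-2-enoyl}oxy)-4-[(chloromethanesulfonyl)oxy]-5-(propan-2-yl)cyclohex-2-en-1-one F2. Displacement with EtCO2Cs and 18-crown-6 in toluene at rt should proceed with inversion and come back to the route at 22.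

Step 4. The vinyllithium may decompose by β-elimination of silanolate to an allene or by oxygen-to-carbon silyl shift, or acyl transfer to the deprotonated amide may stall. The fallback avoids organolithium chemistry. Setting out from 7, Nozaki–Hiyama–Kishi coupling with ethyl glyoxylate (CCOC(=O)C=O; CrCl2, NiCl2 (cat.), DMF, rt) should give ethyl (3Z,5S)-3-{[(tert-butyldimethylsilyl)oxy]methyl}-2-hydroxy-5-[(4-methoxybenzyl)oxy]-7-methylocta-3,6-dienoate F3 as a mixture at the new carbinol, which does not matter. Reduction with LiBH4 in THF at 0 °C would give (3Z,5S)-3-{[(tert-butyldimethylsilyl)oxy]methyl}-5-[(4-methoxybenzyl)oxy]-7-methylocta-3,6-diene-1,2-diol F4. Double Swern oxidation ((COCl)2, DMSO, Et3N, CH2Cl2, −78 °C) of the diol should give the vicinal dicarbonyl, so the fallback comes back to the route at 12 and step 5 is not needed.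

**Further compounds**

F1 | step 6 | (4R,5R,6R)-2-{[(tert-butyldimethylsilyl)oxy]methyl}-5-(2-chloropropan-2-yl)-6-hydroxy-4-[(4-methoxybenzyl)oxy]cyclohex-2-en-1-one | COc1ccc(CO[C@@H]2C=C(CO[Si](C)(C)C(C)(C)C)C(=O)[C@H](O)[C@H]2C(C)(C)Cl)cc1
F2 | step 12 | (4R,5R,6R)-2-{[(tert-butyldimethylsilyl)oxy]methyl}-6-({(2E)-4-[(tert-butyldimethylsilyl)oxy]-2-methylbut-2-enoyl}oxy)-4-[(chloromethanesulfonyl)oxy]-5-(propan-2-yl)cyclohex-2-en-1-one | ClCS(=O)(=O)O[C@@H]1C=C(CO[Si](C)(C)C(C)(C)C)C(=O)[C@H](OC(=O)/C(C)=C/CO[Si](C)(C)C(C)(C)C)[C@H]1C(C)C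
F3 | step 4 | ethyl (3Z,5S)-3-{[(tert-butyldimethylsilyl)oxy]methyl}-2-hydroxy-5-[(4-methoxybenzyl)oxy]-7-methylocta-3,6-dienoate | CC(C)=C[C@H](OCc1ccc(OC)cc1)/C=C(\C(O)C(=O)OCC)CO[Si](C)(C)C(C)(C)C
F4 | step 4 | (3Z,5S)-3-{[(tert-butyldimethylsilyl)oxy]methyl}-5-[(4-methoxybenzyl)oxy]-7-methylocta-3,6-diene-1,2-diol | CC(C)=C[C@H](OCc1ccc(OC)cc1)/C=C(\C(O)CO)CO[Si](C)(C)C(C)(C)C
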